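**Retrosynthetic overview**
1. Feature: in ring A (the phloroglucinol core) the two benzylic stereocentres are the CH(i-Pr) carbons on C3 and C5. Each stands ortho to a phenolic oxygen (O2, O6), and C1, the only other ortho site of both oxygens, carries the hexanoyl group. Each aryl–CH bond can therefore be read as the trace of an O-to-C allyl shift.
2. Endgame: the three benzyl ethers come off last. Each syncarpic ring (rings B and C) is opened at its C2–C3 bond (retro-Dieckmann) to a 2,2,4,4-tetramethyl-3,5-dioxo ester arm. That arm comes from aldol addition and oxidation of an ArCH(i-Pr)CH2CHO arm with the enolate of methyl 2,2,4-trimethyl-3-oxopentanoate, the methanolysis product of tetramethylcyclobutanedione.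
3. The CH2CHO arms come from (E)-propenyl groups by ethenolysis, hydroboration–oxidation and alcohol oxidation.
4. Key disconnection: both aryl–CH(i-Pr) bonds are made at once by a double ortho aromatic Claisen rearrangement of a bis[(R,E)-allyl] ether. The ether is made by Mitsunobu inversion of the (S)-allylic alcohol (CBS reduction) on 4-O-benzyl hexanoylphloroglucinol.
5. Ring order: ring A is bought as phloroglucinol, no ring forms in the key step, and rings B and C close together in step 13.

Key step: step 5

Remark 1: the target SMILES encodes the C2-symmetric (R,R) isomer, not the meso form; the enol drawn is one of several interconverting tautomers.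
Remark 2: in every twofold step the two arms react one after the other in the same flask; the half-converted species is numbered only in the key step.

**Step 1**
Reactants: 1 phloroglucinol; 2 hexanoyl chloride
Product: 3 1-(2,4,6-trihydroxyphenyl)hexan-1-one
Conditions: AlCl3 (4 equiv), CH2Cl2–PhNO2, 40 °C; aq. HCl
Reagents that add atoms: none
Why: Friedel–Crafts acylation of the very electron-rich ring should stop after one acyl group because the product is deactivated and held as an aluminium chelate.

**Step 2**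
Reactants: 3 1-(2,4,6-trihydroxyphenyl)hexan-1-one
Product: 4 1-[4-(benzyloxy)-2,6-dihydroxyphenyl]hexan-1-one
Conditions: BnBr (1.0 equiv), K2CO3 (1.0 equiv), acetone, reflux
Reagents that add atoms: benzyl bromide, BrCc1ccccc1
Why: Williamson etherification with one equivalent of base should address the para hydroxyl, which is the most acidic and the only one not hydrogen-bonded to the ketone, and any dibenzyl ether is removed by chromatography.

**Step 3**
Reactants: 5 (E)-5-methylhex-3-en-2-one
Product: 6 (2S,3E)-5-methylhex-3-en-2-ol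
Conditions: (R)-2-methyl-CBS-oxazaborolidine (10 mol %), BH3·SMe2, THF, −30 °C; aq. NH4Cl
Reagents that add atoms: none
Why: In this Corey–Bakshi–Shibata reduction the ketone binds the oxazaborolidine–borane complex with the alkenyl group as the large substituent, so the (R)-catalyst should deliver hydride to the face that gives the (S)-carbinol, with 1,2-reduction outrunning hydroboration at low temperature.

**Step 4**
Reactants: 4 1-[4-(benzyloxy)-2,6-dihydroxyphenyl]hexan-1-one; 6 (2S,3E)-5-methylhex-3-en-2-ol (2.4 equiv)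
Product: 7 1-[4-(benzyloxy)-2,6-bis[[(2R,3E)-5-methylhex-3-en-2-yl]oxy]phenyl]hexan-1-one
Conditions: PPh3, DIAD (2.5 equiv each), PhMe, 0 °C to rt
Reagents that add atoms: none
Why: In this twofold Mitsunobu etherification the acidic acylphenol hydroxyls displace the alkoxyphosphonium ion by SN2 with inversion ((S)-alcohol to (R)-ether), the isopropyl-bearing alkene terminus being too hindered for SN2′ attack, and because two units of 6 are attached most of its minor enantiomer ends in a meso-type diastereomer that can be removed at this or a later stage (Horeau amplification).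

**Step 5**
Reactants: 7 1-[4-(benzyloxy)-2,6-bis[[(2R,3E)-5-methylhex-3-en-2-yl]oxy]phenyl]hexan-1-one
Product: 11 1-[4-(benzyloxy)-2,6-dihydroxy-3,5-bis[(3S,4E)-2-methylhex-4-en-3-yl]phenyl]hexan-1-one, via first ortho-dienone 8 (not isolated), via mono-rearranged phenol ether 9 (not isolated), via second ortho-dienone 10 (not isolated)
Conditions: Eu(fod)3 (20 mol %), PhMe, 100 °C, Ar
Reagents that add atoms: none
Why: Each allyl aryl ether undergoes a concerted suprafacial [3,3]-sigmatropic shift (ortho aromatic Claisen rearrangement), eased by the oxophilic europium centre held between the ketone and ether oxygens, and each ortho-dienone (8, 10) enolises at once to a phenol tied to the hexanoyl carbonyl by a hydrogen bond. The closest known reaction type is the thermal or Eu(fod)3-promoted Claisen rearrangement of enantioenriched (E)-1,3-dialkylallyl aryl ethers with 1,3-chirality transfer. No ring is closed; the two skeletal bonds C3–CH(i-Pr) and C5–CH(i-Pr) are formed. Each new benzylic centre is controlled by the carbinol centre it replaces: carbon bonds to the allyl face from which oxygen departs, and with the carbinol methyl group pseudo-equatorial the (R,E)-ether gives the (S)-centre together with an (E)-propenyl group, chair and boat arrays leading to the same centre because the ring-carbon centre of the dienone is erased on enolisation. Site selectivity comes from the hexanoyl group at C1, which leaves C3 and C5 as the only ortho carbons from which a dienone can rearomatise, a shift to C1 being reversible. Chemoselectivity after the shift rests on the chelated phenols, which are poor proton donors towards the new alkenes and so should hold back the abnormal Claisen pathway and ring closure to chromans.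

**Step 6**
Reactants: 11 1-[4-(benzyloxy)-2,6-dihydroxy-3,5-bis[(3S,4E)-2-methylhex-4-en-3-yl]phenyl]hexan-1-one
Product: 12 1-[2,4,6-tris(benzyloxy)-3,5-bis[(3S,4E)-2-methylhex-4-en-3-yl]phenyl]hexan-1-one
Conditions: BnBr (3 equiv), Cs2CO3 (3 equiv), DMF, 50 °C
Reagents that add atoms: benzyl bromide, BrCc1ccccc1
Why: Williamson etherification in a polar aprotic medium breaks the hydrogen bonds and O-alkylates both phenoxides, which removes the acidic protons ahead of the metathesis, borane and enolate steps and lets one hydrogenolysis free all three phenols at the end.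

**Step 7**
Reactants: 12 1-[2,4,6-tris(benzyloxy)-3,5-bis[(3S,4E)-2-methylhex-4-en-3-yl]phenyl]hexan-1-one
Product: 13 1-[2,4,6-tris(benzyloxy)-3,5-bis[(3S)-4-methylpent-1-en-3-yl]phenyl]hexan-1-one
Conditions: second-generation Grubbs catalyst (10 mol %), ethylene (5 bar), 1,4-benzoquinone (20 mol %), PhMe, 60 °C
Reagents that add atoms: ethylene, C=C
Why: In this cross-metathesis with ethylene (ethenolysis) the ruthenium methylidene adds with the metal at the methyl-bearing alkene carbon, away from the crowded benzylic centre, and releases propene, while the stereocentres are untouched and benzoquinone intercepts ruthenium hydrides that could move the double bond.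

**Step 8**
Reactants: 13 1-[2,4,6-tris(benzyloxy)-3,5-bis[(3S)-4-methylpent-1-en-3-yl]phenyl]hexan-1-one
Product: 15 1-[2,4,6-tris(benzyloxy)-3,5-bis[(3R)-1-hydroxy-4-methylpentan-3-yl]phenyl]hexan-1-one, via bis(B-alkyl-9-BBN) adduct 14 (not isolated)
Conditions: 9-BBN (5 equiv), THF, 0 to 50 °C; then NaOH, H2O2, 0 °C to rt
Reagents that add atoms: 9-BBN, B1C2CCCC1CCC2 (atoms kept only in 14); hydrogen peroxide, OO
Why: In this hydroboration–oxidation the bulky borane places boron on the terminal carbon of the monosubstituted alkene far faster than it attacks the doubly ortho-substituted, twisted ketone, any carbinol formed there would be reoxidised in step 9, and the descriptor changes from S to R only through a change of CIP priorities.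

**Step 9**
Reactants: 15 1-[2,4,6-tris(benzyloxy)-3,5-bis[(3R)-1-hydroxy-4-methylpentan-3-yl]phenyl]hexan-1-one
Product: 16 (3R,3'R)-3,3'-[2,4,6-tris(benzyloxy)-5-hexanoyl-1,3-phenylene]bis(4-methylpentanal)
Conditions: Dess–Martin periodinane (3 equiv), CH2Cl2, 0 °C to rt
Reagents that add atoms: none
Why: Dess–Martin oxidation stops at the aldehyde under near-neutral conditions, and the stereocentres are β to the new carbonyl groups and therefore not at risk.

**Step 10**
Reactants: 17 2,2,4,4-tetramethylcyclobutane-1,3-dione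
Product: 18 methyl 2,2,4-trimethyl-3-oxopentanoate
Conditions: NaOMe (5 mol %), MeOH, reflux
Reagents that add atoms: methanol, CO
Why: Alkoxide-catalysed retro-Claisen ring opening of the strained, non-enolisable cyclic 1,3-diketone by methanol is a known reaction of this diketone.

**Step 11**
Reactants: 18 methyl 2,2,4-trimethyl-3-oxopentanoate (3 equiv); 16 (3R,3'R)-3,3'-[2,4,6-tris(benzyloxy)-5-hexanoyl-1,3-phenylene]bis(4-methylpentanal)
Product: 20 dimethyl (7R,7'R)-7,7'-[2,4,6-tris(benzyloxy)-5-hexanoyl-1,3-phenylene]bis(5-hydroxy-2,2,4,4,8-pentamethyl-3-oxononanoate) as a mixture of C5 carbinol epimers, via lithium enolate of the keto ester 19 (not isolated)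
Conditions: LiN(iPr)2 (LDA), THF, −78 to 0 °C; then 16, −78 °C; AcOH quench at −78 °C
Reagents that add atoms: LiN(iPr)2, [Li+].CC(C)[N-]C(C)C (lithium kept only in 19)
Why: In this directed aldol addition the only acidic C–H of 18 is the isopropyl methine, the tetrasubstituted lithium enolate adds to aldehydes faster than it exchanges protons and cannot reach the shielded aryl ketone, the cold quench forestalls lactonisation, and the two new carbinol centres are erased in step 12.

**Step 12**
Reactants: 20 dimethyl (7R,7'R)-7,7'-[2,4,6-tris(benzyloxy)-5-hexanoyl-1,3-phenylene]bis(5-hydroxy-2,2,4,4,8-pentamethyl-3-oxononanoate)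
Product: 21 dimethyl (7R,7'R)-7,7'-[2,4,6-tris(benzyloxy)-5-hexanoyl-1,3-phenylene]bis(2,2,4,4,8-pentamethyl-3,5-dioxononanoate)
Conditions: Dess–Martin periodinane (3 equiv), CH2Cl2, rt
Reagents that add atoms: none
Why: Dess–Martin oxidation of the hindered β-hydroxy ketones under near-neutral conditions avoids retro-aldol cleavage and delivers the non-enolisable 1,3-diketone unit.

**Step 13**
Reactants: 21 dimethyl (7R,7'R)-7,7'-[2,4,6-tris(benzyloxy)-5-hexanoyl-1,3-phenylene]bis(2,2,4,4,8-pentamethyl-3,5-dioxononanoate)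
Product: 22 1-[2,4,6-tris(benzyloxy)-3,5-bis[(1R)-1-(2-hydroxy-3,3,5,5-tetramethyl-4,6-dioxocyclohex-1-en-1-yl)-2-methylpropyl]phenyl]hexan-1-one
Conditions: LiN(iPr)2 (7 equiv), THF, −78 °C to rt; aq. HCl
Reagents that add atoms: none
Why: In this twofold Dieckmann-type (intramolecular Claisen) condensation of a 3,5-dioxo ester the C6 methylene is the only enolisable site of each arm, the 6-(enolendo)-exo-trig closure is helped by four geminal methyl groups and driven by deprotonation of the cyclic β-triketone, the hexanoyl enolate finds no electrophile within reach and is reprotonated on work-up, and the benzylic centres carry no acidic hydrogen.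

**Step 14**
Reactants: 22 1-[2,4,6-tris(benzyloxy)-3,5-bis[(1R)-1-(2-hydroxy-3,3,5,5-tetramethyl-4,6-dioxocyclohex-1-en-1-yl)-2-methylpropyl]phenyl]hexan-1-one
Product: 23 myrtucommulone F, 1-[2,4,6-trihydroxy-3,5-bis[(1R)-1-(2-hydroxy-3,3,5,5-tetramethyl-4,6-dioxocyclohex-1-en-1-yl)-2-methylpropyl]phenyl]hexan-1-one
Conditions: H2 (1 atm), Pd/C, EtOAc–MeOH, rt
Reagents that add atoms: none
Why: Hydrogenolysis of the three benzyl aryl ethers runs under neutral conditions, the enolised triketones and the aryl ketone behave as vinylogous acids that resist hydrogenation, and no acid or base is present that could trigger retro-Michael epimerisation or xanthene formation.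

**Compound list**
1 | phloroglucinol | Oc1cc(O)cc(O)c1 | starting material
2 | hexanoyl chloride | CCCCCC(Cl)=O | starting material
3 | 1-(2,4,6-trihydroxyphenyl)hexan-1-one | CCCCCC(=O)c1c(O)cc(O)cc1O | intermediate
4 | 1-[4-(benzyloxy)-2,6-dihydroxyphenyl]hexan-1-one | CCCCCC(=O)c1c(O)cc(OCc2ccccc2)cc1O | intermediate
5 | (E)-5-methylhex-3-en-2-one | CC(=O)/C=C/C(C)C | starting material
6 | (2S,3E)-5-methylhex-3-en-2-ol | C[C@H](O)/C=C/C(C)C | intermediate
7 | 1-[4-(benzyloxy)-2,6-bis[[(2R,3E)-5-methylhex-3-en-2-yl]oxy]phenyl]hexan-1-one | CCCCCC(=O)c1c(O[C@H](C)/C=C/C(C)C)cc(OCc2ccccc2)cc1O[C@H](C)/C=C/C(C)C | intermediate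
8 | first ortho-dienone, 5-(benzyloxy)-2-hexanoyl-6-[(3S,4E)-2-methylhex-4-en-3-yl]-3-[[(2R,3E)-5-methylhex-3-en-2-yl]oxy]cyclohexa-2,4-dien-1-one (ring C6 undefined) | CCCCCC(=O)C1=C(O[C@H](C)/C=C/C(C)C)C=C(OCc2ccccc2)C([C@H](/C=C/C)C(C)C)C1=O | intermediate
9 | mono-rearranged phenol ether, 1-[4-(benzyloxy)-2-hydroxy-3-[(3S,4E)-2-methylhex-4-en-3-yl]-6-[[(2R,3E)-5-methylhex-3-en-2-yl]oxy]phenyl]hexan-1-one | CCCCCC(=O)c1c(O)c([C@H](/C=C/C)C(C)C)c(OCc2ccccc2)cc1O[C@H](C)/C=C/C(C)C | intermediate
10 | second ortho-dienone, 5-(benzyloxy)-2-hexanoyl-3-hydroxy-4,6-bis[(3S,4E)-2-methylhex-4-en-3-yl]cyclohexa-2,4-dien-1-one (ring C6 undefined) | CCCCCC(=O)C1=C(O)C([C@H](/C=C/C)C(C)C)=C(OCc2ccccc2)C([C@H](/C=C/C)C(C)C)C1=O | intermediate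
11 | 1-[4-(benzyloxy)-2,6-dihydroxy-3,5-bis[(3S,4E)-2-methylhex-4-en-3-yl]phenyl]hexan-1-one | CCCCCC(=O)c1c(O)c([C@H](/C=C/C)C(C)C)c(OCc2ccccc2)c([C@H](/C=C/C)C(C)C)c1O | intermediate
12 | 1-[2,4,6-tris(benzyloxy)-3,5-bis[(3S,4E)-2-methylhex-4-en-3-yl]phenyl]hexan-1-one | CCCCCC(=O)c1c(OCc2ccccc2)c([C@H](/C=C/C)C(C)C)c(OCc2ccccc2)c([C@H](/C=C/C)C(C)C)c1OCc3ccccc3 | intermediate
13 | 1-[2,4,6-tris(benzyloxy)-3,5-bis[(3S)-4-methylpent-1-en-3-yl]phenyl]hexan-1-one | CCCCCC(=O)c1c(OCc2ccccc2)c([C@H](C=C)C(C)C)c(OCc2ccccc2)c([C@H](C=C)C(C)C)c1OCc3ccccc3 | intermediate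
14 | 1-[2,4,6-tris(benzyloxy)-3,5-bis[(3R)-1-(9-borabicyclo[3.3.1]nonan-9-yl)-4-methylpentan-3-yl]phenyl]hexan-1-one | CCCCCC(=O)c1c(OCc2ccccc2)c([C@H](CCB4C5CCCC4CCC5)C(C)C)c(OCc2ccccc2)c([C@H](CCB4C5CCCC4CCC5)C(C)C)c1OCc3ccccc3 | intermediate
15 | 1-[2,4,6-tris(benzyloxy)-3,5-bis[(3R)-1-hydroxy-4-methylpentan-3-yl]phenyl]hexan-1-one | CCCCCC(=O)c1c(OCc2ccccc2)c([C@H](CCO)C(C)C)c(OCc2ccccc2)c([C@H](CCO)C(C)C)c1OCc3ccccc3 | intermediate
16 | (3R,3'R)-3,3'-[2,4,6-tris(benzyloxy)-5-hexanoyl-1,3-phenylene]bis(4-methylpentanal) | CCCCCC(=O)c1c(OCc2ccccc2)c([C@H](CC=O)C(C)C)c(OCc2ccccc2)c([C@H](CC=O)C(C)C)c1OCc3ccccc3 | intermediate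
17 | 2,2,4,4-tetramethylcyclobutane-1,3-dione | CC1(C)C(=O)C(C)(C)C1=O | starting material
18 | methyl 2,2,4-trimethyl-3-oxopentanoate | COC(=O)C(C)(C)C(=O)C(C)C | intermediate
19 | lithium 5-methoxy-2,4,4-trimethyl-5-oxopent-2-en-3-olate | [Li+].COC(=O)C(C)(C)C([O-])=C(C)C | intermediate
20 | dimethyl (7R,7'R)-7,7'-[2,4,6-tris(benzyloxy)-5-hexanoyl-1,3-phenylene]bis(5-hydroxy-2,2,4,4,8-pentamethyl-3-oxononanoate), C5 epimers | CCCCCC(=O)c1c(OCc2ccccc2)c([C@H](CC(O)C(C)(C)C(=O)C(C)(C)C(=O)OC)C(C)C)c(OCc2ccccc2)c([C@H](CC(O)C(C)(C)C(=O)C(C)(C)C(=O)OC)C(C)C)c1OCc3ccccc3 | intermediate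
21 | dimethyl (7R,7'R)-7,7'-[2,4,6-tris(benzyloxy)-5-hexanoyl-1,3-phenylene]bis(2,2,4,4,8-pentamethyl-3,5-dioxononanoate) | CCCCCC(=O)c1c(OCc2ccccc2)c([C@H](CC(=O)C(C)(C)C(=O)C(C)(C)C(=O)OC)C(C)C)c(OCc2ccccc2)c([C@H](CC(=O)C(C)(C)C(=O)C(C)(C)C(=O)OC)C(C)C)c1OCc3ccccc3 | intermediate
22 | 1-[2,4,6-tris(benzyloxy)-3,5-bis[(1R)-1-(2-hydroxy-3,3,5,5-tetramethyl-4,6-dioxocyclohex-1-en-1-yl)-2-methylpropyl]phenyl]hexan-1-one | CCCCCC(=O)c1c(OCc2ccccc2)c([C@H](C4=C(O)C(C)(C)C(=O)C(C)(C)C4=O)C(C)C)c(OCc2ccccc2)c([C@H](C4=C(O)C(C)(C)C(=O)C(C)(C)C4=O)C(C)C)c1OCc3ccccc3 | intermediate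
23 | myrtucommulone F, (R,R) | CCCCCC(=O)c1c(O)c([C@H](C2=C(O)C(C)(C)C(=O)C(C)(C)C2=O)C(C)C)c(O)c([C@H](C2=C(O)C(C)(C)C(=O)C(C)(C)C2=O)C(C)C)c1O | target

**Step count**
Total steps: 14. Longest linear sequence: 12 (steps 1, 2, 4–9, 11–14).

**Steps most likely to fail**

**Step 5 (key step).**
- Heterolysis of the secondary allylic C–O bond is possible because the acylphenoxide leaves easily. It would cost the allyl unit as a diene, or let it recombine without facial memory.
- Leakage through the arrangement with a pseudo-axial methyl group would invert the new centre.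
- Proton transfer from a freed phenol to the alkene would open the abnormal Claisen pathway.

The fallback sets out from 4 and returns at 15. Both aryl–carbon bonds would instead be made by an iminium-catalysed Friedel–Crafts alkylation–hemiacetalisation of 4 with (E)-4-methylpent-2-enal. The catalyst is diphenylprolinol trimethylsilyl ether of the absolute configuration that gives the (R)-centres, with benzoic acid in PhMe. This is a known reaction type of electron-rich phenols and should give the bis(chroman-2-ol) F1. NaBH4 in MeOH would reduce the lactols through their open hydroxy-aldehyde form to the bisphenol diol F2, the phenoxide-deactivated ketone staying intact. Phenol-selective benzylation (BnBr, K2CO3, DMF) then rejoins the route at 15.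

**Step 13.**
- The hindered enolate may attack through oxygen and close enol δ-lactones.
- Liberated methoxide may cleave the non-enolisable 1,3-diketone by a retro-Claisen process.
- Closure onto the neopentyl-type ester may be slow next to the crowded benzylic carbon.

The fallback sets out from 16 and returns at 22, replacing the ester electrophile by a sterically slim nitrile.
- The ketonitrile 2,2,4-trimethyl-3-oxopentanenitrile F3 is made from isobutyronitrile, LiN(iPr)2 and isobutyryl chloride.
- F3 is deprotonated with LiN(iPr)2 and added to 16 to give the bis(hydroxy ketonitrile) F4.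
- Dess–Martin oxidation gives the bis(diketonitrile) F5.
- KOtBu in THF would close both rings by a Thorpe–Ziegler-type attack of the ketone enolate on the nitrile. This releases no alkoxide and offers no stable O-acylation outlet, and it should give the bis(3-aminocyclohexenone) F6.
- Hydrolysis of the vinylogous amides (aq. HCl, THF, reflux) delivers 22.

**Step 7.**
- Metallacycle formation at the crowded alkenes may be slow.
- The ruthenium methylidene may decay under ethylene.
- Hydride-mediated migration of the double bond into conjugation with ring A would destroy the stereocentres.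

The fallback sets out from 12 and returns at 13, cutting the alkene and rebuilding it by one carbon. Lemieux–Johnson cleavage (OsO4 cat., NaIO4, 2,6-lutidine, dioxane–water) gives the bis(α-aryl aldehyde) F7. F7 is methylenated at once under non-basic, aldehyde-selective Takai conditions (CH2I2, Zn, Ti(OiPr)4, THF). The acidic α-hydrogen is then not exchanged and the aryl ketone is left alone, giving 13.

**Further compounds**
F1 | step 5 | (4R,6R)-5-(benzyloxy)-10-hexanoyl-4,6-di(propan-2-yl)-3,4,6,7-tetrahydro-2H,8H-pyrano[3,2-g]chromene-2,8-diol (lactol epimers) | CCCCCC(=O)c1c2OC(O)C[C@H](C(C)C)c2c(OCc3ccccc3)c3c1OC(O)C[C@@H]3C(C)C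
F2 | step 5 | 1-[4-(benzyloxy)-2,6-dihydroxy-3,5-bis[(3R)-1-hydroxy-4-methylpentan-3-yl]phenyl]hexan-1-one | CCCCCC(=O)c1c(O)c([C@H](CCO)C(C)C)c(OCc2ccccc2)c([C@H](CCO)C(C)C)c1O
F3 | step 13 | 2,2,4-trimethyl-3-oxopentanenitrile | CC(C)C(=O)C(C)(C)C#N
F4 | step 13 | (7R,7'R)-7,7'-[2,4,6-tris(benzyloxy)-5-hexanoyl-1,3-phenylene]bis(5-hydroxy-2,2,4,4,8-pentamethyl-3-oxononanenitrile), C5 epimers | CCCCCC(=O)c1c(OCc2ccccc2)c([C@H](CC(O)C(C)(C)C(=O)C(C)(C)C#N)C(C)C)c(OCc2ccccc2)c([C@H](CC(O)C(C)(C)C(=O)C(C)(C)C#N)C(C)C)c1OCc3ccccc3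
F5 | step 13 | (7R,7'R)-7,7'-[2,4,6-tris(benzyloxy)-5-hexanoyl-1,3-phenylene]bis(2,2,4,4,8-pentamethyl-3,5-dioxononanenitrile) | CCCCCC(=O)c1c(OCc2ccccc2)c([C@H](CC(=O)C(C)(C)C(=O)C(C)(C)C#N)C(C)C)c(OCc2ccccc2)c([C@H](CC(=O)C(C)(C)C(=O)C(C)(C)C#N)C(C)C)c1OCc3ccccc3
F6 | step 13 | 1-[2,4,6-tris(benzyloxy)-3,5-bis[(1R)-1-(2-amino-3,3,5,5-tetramethyl-4,6-dioxocyclohex-1-en-1-yl)-2-methylpropyl]phenyl]hexan-1-one | CCCCCC(=O)c1c(OCc2ccccc2)c([C@H](C4=C(N)C(C)(C)C(=O)C(C)(C)C4=O)C(C)C)c(OCc2ccccc2)c([C@H](C4=C(N)C(C)(C)C(=O)C(C)(C)C4=O)C(C)C)c1OCc3ccccc3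
F7 | step 7 | (2R,2'R)-2,2'-[2,4,6-tris(benzyloxy)-5-hexanoyl-1,3-phenylene]bis(3-methylbutanal) | CCCCCC(=O)c1c(OCc2ccccc2)c([C@H](C=O)C(C)C)c(OCc2ccccc2)c([C@H](C=O)C(C)C)c1OCc3ccccc3
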